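**Retrosynthetic overview**
1. Feature: in the oxolane (O1, C2 aryl, C3 CH2OH, C4 aroyl, C5 H2), C2 is benzylic to the 3,4,5-trimethoxyphenyl ring and para to its 4-methoxy group. The 3,4-dimethoxyphenyl ring is conjugated to the C4 carbonyl and has no benzylic C-H, so C2 can remain a plain CH2 until the end.
2. Disconnection 1 (last bond, only ring of the target): O1-C2 is opened to the (2R,3R) keto diol with a C2 methylene. In the forward direction, DDQ abstracts hydride and the C5 hydroxyl captures the cation.
3. Disconnection 2: the ketone comes from a 1,3-dithiane. Both CH2OH groups come from LiAlH4 opening of a gamma-menthyloxy butyrolactone, a temporary ring that is not kept.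
4. Disconnection 3: C4-C(acyl) and C3-C2 come from one three-component coupling of lithiated veratraldehyde dithiane, (5R)-menthyloxybutenolide and trimethoxybenzyl bromide. The 3,4-trans lactone maps onto the 3,4-cis oxolane because at C3 the ring bond passes from the lactone carbonyl carbon to the benzyl carbon.
5. Ring order: the auxiliary lactone is bought and opened in step 3. The oxolane is closed last, in step 5.

Key step: step 5

Remark: open-chain intermediates carry the oxolane numbers of the target (O1, C2, C3, C4, C5), the lactones carry lactone numbers (O1, C2 carbonyl, C3, C4, C5 acetal), and the menthyloxybutenolide and the benzyl bromide are taken as catalogue compounds.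

**Step 1**
Reactants: 1 3,4-dimethoxybenzaldehyde; 2 propane-1,3-dithiol
Product: 3 2-(3,4-dimethoxyphenyl)-1,3-dithiane
Conditions: BF3·OEt2 (10 mol %), CH2Cl2, 0 °C to rt
Reagents that add atoms: none
Why: Lewis acid catalysed dithioacetalisation of an aromatic aldehyde is reliable, forms no stereocentre and gives the acyl anion equivalent needed for Corey-Seebach umpolung.

**Step 2**
Reactants: 3 2-(3,4-dimethoxyphenyl)-1,3-dithiane; 4 (5R)-5-(l-menthyloxy)furan-2(5H)-one; 5 3,4,5-trimethoxybenzyl bromide
Product: 8 (3R,4R,5R)-4-[2-(3,4-dimethoxyphenyl)-1,3-dithian-2-yl]-5-(l-menthyloxy)-3-(3,4,5-trimethoxybenzyl)oxolan-2-one, via lithiated dithiane 6 (not isolated), via lithium enolate 7 (not isolated)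
Conditions: n-BuLi, THF, -78 to -20 °C; 4, -78 °C; 5, DMPU, -78 °C to rt; aq. NH4Cl
Reagents that add atoms: none
Why: In this Corey-Seebach umpolung with tandem Michael addition and enolate alkylation, the soft anion 6 attacks C4 of butenolide 4 on the face opposite the C5 menthyloxy group (sets 4R, the future oxolane C4), and enolate 7 is then benzylated by SN2 at C3 opposite the bulky dithianyl group (sets 3R, the future oxolane C3), so the 3,4-trans-4,5-trans lactone should form as one diastereomer.

**Step 3**
Reactants: 8 the (3R,4R,5R) lactone of step 2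
Product: 9 (2R,3R)-2-[2-(3,4-dimethoxyphenyl)-1,3-dithian-2-yl]-3-(3,4,5-trimethoxybenzyl)butane-1,4-diol
Conditions: LiAlH4, THF, 0 °C to rt; H2O, 15% aq. NaOH, H2O
Reagents that add atoms: none
Why: In this exhaustive LiAlH4 reduction of a gamma-alkoxy lactone, hydride opens the lactone, the released hemiacetal alkoxide expels menthoxide and the resulting aldehyde is reduced at once, which turns lactone C2 and C5 into the two CH2OH groups without touching the dithiane, the aryl ethers or the two stereocentres.

**Step 4**
Reactants: 9 the (2R,3R) dithiane diol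
Product: 10 (2R,3R)-1-(3,4-dimethoxyphenyl)-4-hydroxy-2-(hydroxymethyl)-3-(3,4,5-trimethoxybenzyl)butan-1-one (open-chain keto diol)
Conditions: Hg(ClO4)2·3H2O (1.5 equiv), CaCO3, THF-H2O (5:1), 0 °C
Reagents that add atoms: water, O
Why: In this mercury-assisted dithiane hydrolysis, thiophilic divalent mercury ionises the C-S bonds quickly at 0 °C and water delivers the carbonyl oxygen, while suspended CaCO3 takes up the HClO4 so that the new enolisable C4-H and the beta-hydroxy ketone see neither acid nor base.

**Step 5**
Reactants: 10 the (2R,3R) keto diol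
Product: 12 Magnone B (2S,3R,4R; 2,3-trans; 3,4-cis), via C2 benzylic cation 11 (not isolated)
Conditions: DDQ (1.05 equiv, in portions), 4 Å molecular sieves, CH2Cl2, 0 °C to rt; aq. L-ascorbic acid, then brief aq. NaHCO3 wash
Reagents that add atoms: none
Why: DDQ forms a charge-transfer complex with the electron-rich 3,4,5-trimethoxyphenyl ring and removes hydride from the adjoining C2 methylene, giving cation 11, which the para methoxy oxygen stabilises in its quinoid oxocarbenium form; the C5 hydroxyl adds to C2 and the proton ends on the hydroquinone anion. The closest known reaction type is the DDQ-mediated benzylic C-H oxidation of alkoxyarenes with capture by a tethered alcohol, the reaction that converts dibenzylbutanediol lignans into 2-aryl oxolanes. The oxolane closes in the 5-exo-trig mode, O1 attacking trigonal C2 while the C2-aryl pi bond stays outside the new ring. The new C2 centre is controlled by C3 and C4: their CH2OH and aroyl groups lie on the same face of the forming envelope, so the aryl group takes the opposite face (2S; 2,3-trans), the alternative being an all-cis trisubstituted ring. Site selectivity is secured because C2 holds the only benzylic C-H bonds and the dimethoxyphenyl ring is made electron-poor by its carbonyl group, and hydroxyl selectivity because the C3 arm could only close an oxetane. About one equivalent of DDQ, a dry medium and the absence of added acid keep down a second hydride loss from C2-H of 12, Friedel-Crafts capture of 11 by the aroyl ring and enolisation at C4.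

**Compound list**
1 | 3,4-dimethoxybenzaldehyde | COc1ccc(C=O)cc1OC | starting material
2 | propane-1,3-dithiol | SCCCS | starting material
3 | 2-(3,4-dimethoxyphenyl)-1,3-dithiane | COc1ccc(C2SCCCS2)cc1OC | intermediate
4 | (5R)-5-(l-menthyloxy)furan-2(5H)-one | O=C1O[C@@H](O[C@@H]2C[C@H](C)CC[C@H]2C(C)C)C=C1 | starting material
5 | 3,4,5-trimethoxybenzyl bromide | COc1cc(CBr)cc(OC)c1OC | starting material
6 | 2-lithio-2-(3,4-dimethoxyphenyl)-1,3-dithiane | [Li]C1(SCCCS1)c2ccc(OC)c(OC)c2 | intermediate
7 | lithium enolate of (4R,5R)-4-[2-(3,4-dimethoxyphenyl)-1,3-dithian-2-yl]-5-(l-menthyloxy)oxolan-2-one | [Li]OC1=C[C@@H](C2(SCCCS2)c3ccc(OC)c(OC)c3)[C@H](O[C@@H]4C[C@H](C)CC[C@H]4C(C)C)O1 | intermediate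
8 | (3R,4R,5R)-4-[2-(3,4-dimethoxyphenyl)-1,3-dithian-2-yl]-5-(l-menthyloxy)-3-(3,4,5-trimethoxybenzyl)oxolan-2-one | O=C1O[C@@H](O[C@@H]2C[C@H](C)CC[C@H]2C(C)C)[C@H](C3(SCCCS3)c4ccc(OC)c(OC)c4)[C@H]1Cc5cc(OC)c(OC)c(OC)c5 | intermediate
9 | (2R,3R)-2-[2-(3,4-dimethoxyphenyl)-1,3-dithian-2-yl]-3-(3,4,5-trimethoxybenzyl)butane-1,4-diol | COc1ccc(C2(SCCCS2)[C@@H](CO)[C@H](CO)Cc3cc(OC)c(OC)c(OC)c3)cc1OC | intermediate
10 | (2R,3R)-1-(3,4-dimethoxyphenyl)-4-hydroxy-2-(hydroxymethyl)-3-(3,4,5-trimethoxybenzyl)butan-1-one | COc1ccc(C(=O)[C@@H](CO)[C@H](CO)Cc2cc(OC)c(OC)c(OC)c2)cc1OC | intermediate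
11 | C2 benzylic cation of 10 (quinoid oxocarbenium form, counter-ion the DDQ hydroquinone anion) | COc1ccc(C(=O)[C@@H](CO)[C@H](CO)[CH+]c2cc(OC)c(OC)c(OC)c2)cc1OC | intermediate
12 | Magnone B, (3,4-dimethoxyphenyl)[(3R,4R,5S)-4-(hydroxymethyl)-5-(3,4,5-trimethoxyphenyl)oxolan-3-yl]methanone | COc1ccc(C(=O)[C@H]2CO[C@H](c3cc(OC)c(OC)c(OC)c3)[C@H]2CO)cc1OC | target

Total step count: 5
Longest linear sequence: 5 steps (1, 3, 8, 9, 10, 12)

**Steps most likely to fail**

**Step 5.**
- The first hydride abstraction may be slow, because the flanked 4-methoxy group is twisted out of conjugation and the 3- and 5-methoxy groups are meta to C2.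
- A second hydride abstraction from the new, ether-activated C2-H may then compete.
- The hydroquinone formed may promote enolisation at C4, with drift to the all-trans ring, or dehydration through the hemiketal of the gamma-hydroxy ketone.
- Fallback: it sets out from enolate 7 (made from 3 and 4 as in step 2) and comes back at 12 through the same cation 11, with C2 delivered already oxygenated so that no oxidant meets the product. Enolate 7 is trapped at -78 °C with 3,4,5-trimethoxybenzaldehyde instead of 5 to give the aldol lactone F1, whose carbinol configuration is irrelevant. LiAlH4 gives the dithiane triol F2, and Hg(ClO4)2 with CaCO3 in aqueous THF gives the keto triol F3. A catalytic amount of camphorsulfonic acid in CH2Cl2 at 0 °C then ionises only the trimethoxybenzylic alcohol, after which the C5 hydroxyl closes O1-C2.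

**Step 4.**
- Configuration at C4 may be lost while the ketone is unveiled next to two free hydroxyls, by proton loss from the cyclic oxocarbenium ion that the C3 arm can form.
- Beta-elimination of the C5 hydroxyl is also possible.
- The electron-rich ring may be mercurated.
- Fallback: it sets out from 8 and comes back at 10. The dithiane is hydrolysed on the lactone (Hg(ClO4)2, CaCO3, aqueous THF), where no hydroxyl is free and C4 stands trans to both ring neighbours, so enolisation cannot erode it; this gives the keto lactone F4. LiAlH4 reduces lactone, acetal and ketone to the benzylic triol F5 (carbinol epimers). MnO2 in CH2Cl2 re-oxidises only the benzylic alcohol under neutral conditions.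

**Step 2.**
- SN2 benzylation of the congested enolate may lag behind proton transfer and retro-addition on warming, so the unalkylated adduct accumulates.
- Fallback: it sets out from 4 and comes back at 10, with the roles of the two aryl units exchanged so that a fast aldol trapping replaces the slow alkylation. 3,4,5-Trimethoxybenzaldehyde and 2 give 2-(3,4,5-trimethoxyphenyl)-1,3-dithiane F6. Its lithio derivative adds to 4 anti to the menthyloxy group, and the enolate is trapped at -78 °C with aldehyde 1 to give the aldol lactone F7. Raney Ni in ethanol at rt cuts the dithiane down to CH2 and gives the benzyl lactone F8. LiAlH4 then gives the same benzylic triol F5, and MnO2 gives 10. The 2,3-disubstituted butane-1,4-diol core maps onto itself by a twofold rotation that exchanges its ends, so the same auxiliary 4 leads to the same enantiomer.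

**Further compounds**
F1 | step 5 | 3,4-trans-4,5-trans aldol lactone, 8 with CH(OH) in place of the benzylic CH2 (carbinol epimers) | O=C1O[C@@H](O[C@@H]2C[C@H](C)CC[C@H]2C(C)C)[C@H](C3(SCCCS3)c4ccc(OC)c(OC)c4)[C@H]1C(O)c5cc(OC)c(OC)c(OC)c5
F2 | step 5 | dithiane triol, 9 with a C2 hydroxyl (carbinol epimers) | COc1ccc(C2(SCCCS2)[C@@H](CO)[C@H](CO)C(O)c3cc(OC)c(OC)c(OC)c3)cc1OC
F3 | step 5 | keto triol, 10 with a C2 hydroxyl (carbinol epimers) | COc1ccc(C(=O)[C@@H](CO)[C@H](CO)C(O)c2cc(OC)c(OC)c(OC)c2)cc1OC
F4 | step 4 | keto lactone, 4-(3,4-dimethoxybenzoyl)-5-(l-menthyloxy)-3-(3,4,5-trimethoxybenzyl)oxolan-2-one, configuration as in 8 | O=C1O[C@@H](O[C@@H]2C[C@H](C)CC[C@H]2C(C)C)[C@H](C(=O)c3ccc(OC)c(OC)c3)[C@H]1Cc4cc(OC)c(OC)c(OC)c4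
F5 | step 4 | benzylic triol, 10 with CH(OH) in place of the ketone (carbinol epimers) | COc1ccc(C(O)[C@@H](CO)[C@H](CO)Cc2cc(OC)c(OC)c(OC)c2)cc1OC
F6 | step 2 | 2-(3,4,5-trimethoxyphenyl)-1,3-dithiane | COc1cc(C2SCCCS2)cc(OC)c1OC
F7 | step 2 | 3,4-trans-4,5-trans lactone with 4-[2-(3,4,5-trimethoxyphenyl)-1,3-dithian-2-yl] and 3-[(3,4-dimethoxyphenyl)(hydroxy)methyl] groups (carbinol epimers) | O=C1O[C@@H](O[C@@H]2C[C@H](C)CC[C@H]2C(C)C)[C@H](C3(SCCCS3)c4cc(OC)c(OC)c(OC)c4)[C@H]1C(O)c5ccc(OC)c(OC)c5
F8 | step 2 | 3,4-trans-4,5-trans lactone with 4-(3,4,5-trimethoxybenzyl) and 3-[(3,4-dimethoxyphenyl)(hydroxy)methyl] groups (carbinol epimers) | O=C1O[C@@H](O[C@@H]2C[C@H](C)CC[C@H]2C(C)C)[C@H](Cc3cc(OC)c(OC)c(OC)c3)[C@H]1C(O)c4ccc(OC)c(OC)c4
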